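**Retrosynthetic overview**
- The pyranone ring is the only ring made and it is made last: the O1–C2 bond is formed by an enantioselective 6-endo oxa-Michael addition of the 2-hydroxyl onto a 2-aryl-1-(2-hydroxyaryl)propenone, and protonation of the resulting enol sets C3.
- The enone comes from α-methylenation of the deoxybenzoin; the C2 carbon is supplied by Eschenmoser's salt.
- The deoxybenzoin comes from Pd-catalysed α-arylation of the A-ring methyl ketone with the B-ring aryl bromide (C3–C1' bond).
- The A-ring ketone comes from 4,6-dibromoresorcinol by two successive Br/Li exchanges (geranyl bromide, then a Weinreb acetamide). The phenols travel as 1-ethoxyethyl acetals, which the acid catalyst of the last step removes.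

The TRIP enantiomer that leads to the 3S ketone is assigned by a test reaction. The 1-ethoxyethyl acetal carbons are stereorandom (diastereomer mixtures, written without descriptors) and all are removed in step 7.

**Step 1**
Reactants: 1 4,6-dibromobenzene-1,3-diol; 2 ethyl vinyl ether
Product: 3 1,5-dibromo-2,4-bis(1-ethoxyethoxy)benzene
Conditions: 2 (4 equiv), PPTS (5 mol %), CH2Cl2, 0 °C → rt; Et3N quench
Reagents that add atoms: ethyl vinyl ether C=COCC
Why: Acid-catalysed addition of the phenols to the enol ether (acetal protection) masks both OH groups as acetals that are stable to organolithiums, bases and Pd(0) yet very acid-labile.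

**Step 2**
Reactants: 3 1,5-dibromo-2,4-bis(1-ethoxyethoxy)benzene; 4 geranyl bromide
Product: 7 1-bromo-5-[(2E)-3,7-dimethylocta-2,6-dien-1-yl]-2,4-bis(1-ethoxyethoxy)benzene, via aryllithium 5 (not isolated), via arylcopper 6 (not isolated)
Conditions: n-BuLi (1.0 equiv), THF, −78 °C; CuBr·SMe2 (1.0 equiv), −78 → −40 °C; 4 (1.1 equiv), −40 → 0 °C
Reagents that add atoms: geranyl bromide BrC/C=C(\C)CCC=C(C)C
Why: Bromine–lithium exchange of one of two equivalent C–Br bonds with one equivalent of n-BuLi, transmetalation to copper and SN2 (α-selective) allylic substitution attach the geranyl chain with its 2E geometry kept.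

**Step 3**
Reactants: 7 1-bromo-5-[(2E)-3,7-dimethylocta-2,6-dien-1-yl]-2,4-bis(1-ethoxyethoxy)benzene; 8 N-methoxy-N-methylacetamide
Product: 11 1-{5-[(2E)-3,7-dimethylocta-2,6-dien-1-yl]-2,4-bis(1-ethoxyethoxy)phenyl}ethan-1-one, via aryllithium 9 (not isolated), via lithium hemiaminal 10 (not isolated)
Conditions: n-BuLi (1.05 equiv), THF, −78 °C; 8 (1.5 equiv), −78 → 0 °C; H2O quench
Reagents that add atoms: N-methoxy-N-methylacetamide CC(=O)N(C)OC
Why: A second Br/Li exchange followed by Weinreb ketone synthesis gives the methyl ketone, because the chelated tetrahedral adduct blocks over-addition and collapses only on neutral aqueous quench.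

**Step 4**
Reactants: 12 4-bromo-3-methoxyphenol; 2 ethyl vinyl ether
Product: 13 1-bromo-4-(1-ethoxyethoxy)-2-methoxybenzene
Conditions: 2 (2 equiv), PPTS (5 mol %), CH2Cl2, 0 °C → rt; Et3N quench
Reagents that add atoms: ethyl vinyl ether C=COCC
Why: The same acid-catalysed acetal protection removes the acidic phenol proton that would otherwise consume base and slow oxidative addition in the coupling.

**Step 5**
Reactants: 11 1-{5-[(2E)-3,7-dimethylocta-2,6-dien-1-yl]-2,4-bis(1-ethoxyethoxy)phenyl}ethan-1-one; 13 1-bromo-4-(1-ethoxyethoxy)-2-methoxybenzene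
Product: 14 1-{5-[(2E)-3,7-dimethylocta-2,6-dien-1-yl]-2,4-bis(1-ethoxyethoxy)phenyl}-2-[4-(1-ethoxyethoxy)-2-methoxyphenyl]ethan-1-one
Conditions: Pd2(dba)3 (1.5 mol %), Xantphos (3.6 mol %), NaOtBu (1.3 equiv), 11 (1.1 equiv), THF, 70 °C
Reagents that add atoms: none
Why: Buchwald–Hartwig-type Pd-catalysed α-arylation of a methyl ketone enolate with a wide-bite-angle ligand gives clean mono-arylation, and the acetals and trisubstituted alkenes are inert to the base and to Pd(0).

**Step 6**
Reactants: 14 1-{5-[(2E)-3,7-dimethylocta-2,6-dien-1-yl]-2,4-bis(1-ethoxyethoxy)phenyl}-2-[4-(1-ethoxyethoxy)-2-methoxyphenyl]ethan-1-one; 15 N,N-dimethylmethyleneiminium iodide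
Product: 19 1-{5-[(2E)-3,7-dimethylocta-2,6-dien-1-yl]-2,4-bis(1-ethoxyethoxy)phenyl}-2-[4-(1-ethoxyethoxy)-2-methoxyphenyl]prop-2-en-1-one, via lithium enolate 16 (not isolated), via Mannich base 17 (not isolated), via methiodide 18 (not isolated)
Conditions: LiHMDS (1.1 equiv), THF, −78 °C; 15 (1.3 equiv), −78 °C → rt; MeI (5 equiv), rt; aq. NaHCO3/CH2Cl2, rt
Reagents that add atoms: N,N-dimethylmethyleneiminium iodide C=[N+](C)C.[I-]
Why: Eschenmoser methylenation (Mannich reaction of the enolate, N-quaternisation, E1cB loss of trimethylamine) gives the 1,1-disubstituted enone, and no ring closure can occur because all three phenols are still masked.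

**Step 7**
Reactants: 19 1-{5-[(2E)-3,7-dimethylocta-2,6-dien-1-yl]-2,4-bis(1-ethoxyethoxy)phenyl}-2-[4-(1-ethoxyethoxy)-2-methoxyphenyl]prop-2-en-1-one
Product: 22 (3S)-6-[(2E)-3,7-dimethylocta-2,6-dien-1-yl]-7-hydroxy-3-(4-hydroxy-2-methoxyphenyl)-2,3-dihydro-4H-chromen-4-one, via triol enone 20 (not isolated), via enol 21 (not isolated)
Conditions: TRIP (10 mol %, enantiomer chosen for the configuration of 22), MeOH (3.5 equiv), CH2Cl2/PhMe 1:1, 0 °C → rt; silica chromatography without base
Reagents that add atoms: none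
Why: Proposed new method: one chiral phosphoric acid first transacetalises the three aryl acetals to MeOH, so the phenols appear only as neutral ArOH in a base-free medium and no phenoxide-driven racemic closure can compete; it then binds the chelated 2-hydroxyaryl enone bifunctionally (P=O···HOAr, P–OH···O=C), promotes 6-endo-trig oxa-Michael addition to the unsubstituted CH2 terminus (O1–C2 bond) to give enol 21, and relays the proton to one face of C3 inside its 3,3'-aryl pocket (enantio-determining 1,3-proton shift) to set 3S, the acid being too weak to protonate the geranyl alkenes or to enolise the product quickly; the closest known reactions are the racemic amine-mediated closure of 2'-hydroxy-α-methylenedeoxybenzoins to isoflavanones, chiral Brønsted-acid-catalysed enantioselective protonation of enols and silyl enol ethers of 2-aryl cyclic ketones, phosphoric-acid-catalysed transacetalisation, and bifunctional-catalyst hetero-Michael/enantioselective protonation of α-substituted acrylates.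

**Compound list**
1 | 4,6-dibromobenzene-1,3-diol (4,6-dibromoresorcinol) | Oc1cc(O)c(Br)cc1Br | starting material
2 | ethyl vinyl ether | C=COCC | starting material
3 | 1,5-dibromo-2,4-bis(1-ethoxyethoxy)benzene (acetal carbons unassigned) | CCOC(C)Oc1cc(OC(C)OCC)c(Br)cc1Br | intermediate
4 | geranyl bromide, (2E)-1-bromo-3,7-dimethylocta-2,6-diene | BrC/C=C(\C)CCC=C(C)C | starting material
5 | [5-bromo-2,4-bis(1-ethoxyethoxy)phenyl]lithium | [Li]c1cc(Br)c(OC(C)OCC)cc1OC(C)OCC | intermediate
6 | [5-bromo-2,4-bis(1-ethoxyethoxy)phenyl]copper(I) | [Cu]c1cc(Br)c(OC(C)OCC)cc1OC(C)OCC | intermediate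
7 | 1-bromo-5-[(2E)-3,7-dimethylocta-2,6-dien-1-yl]-2,4-bis(1-ethoxyethoxy)benzene | CCOC(C)Oc1cc(OC(C)OCC)c(C/C=C(\C)CCC=C(C)C)cc1Br | intermediate
8 | N-methoxy-N-methylacetamide | CC(=O)N(C)OC | starting material
9 | {5-[(2E)-3,7-dimethylocta-2,6-dien-1-yl]-2,4-bis(1-ethoxyethoxy)phenyl}lithium | [Li]c1cc(C/C=C(\C)CCC=C(C)C)c(OC(C)OCC)cc1OC(C)OCC | intermediate
10 | lithium 1-aryl-1-[methoxy(methyl)amino]ethan-1-olate (tetrahedral adduct of 9 and 8, racemic at the new carbon) | CC(O[Li])(N(C)OC)c1cc(C/C=C(\C)CCC=C(C)C)c(OC(C)OCC)cc1OC(C)OCC | intermediate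
11 | 1-{5-[(2E)-3,7-dimethylocta-2,6-dien-1-yl]-2,4-bis(1-ethoxyethoxy)phenyl}ethan-1-one | CC(=O)c1cc(C/C=C(\C)CCC=C(C)C)c(OC(C)OCC)cc1OC(C)OCC | intermediate
12 | 4-bromo-3-methoxyphenol | COc1cc(O)ccc1Br | starting material
13 | 1-bromo-4-(1-ethoxyethoxy)-2-methoxybenzene | CCOC(C)Oc1ccc(Br)c(OC)c1 | intermediate
14 | 1-{5-geranyl-2,4-bis(1-ethoxyethoxy)phenyl}-2-[4-(1-ethoxyethoxy)-2-methoxyphenyl]ethan-1-one | O=C(Cc1ccc(OC(C)OCC)cc1OC)c1cc(C/C=C(\C)CCC=C(C)C)c(OC(C)OCC)cc1OC(C)OCC | intermediate
15 | N,N-dimethylmethyleneiminium iodide (Eschenmoser's salt) | C=[N+](C)C.[I-] | starting material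
16 | lithium (Z)-enolate of 14 | [Li]O/C(=C\c1ccc(OC(C)OCC)cc1OC)c1cc(C/C=C(\C)CCC=C(C)C)c(OC(C)OCC)cc1OC(C)OCC | intermediate
17 | Mannich base, 3-(dimethylamino)-2-aryl-1-arylpropan-1-one (racemic at C2) | CN(C)CC(C(=O)c1cc(C/C=C(\C)CCC=C(C)C)c(OC(C)OCC)cc1OC(C)OCC)c1ccc(OC(C)OCC)cc1OC | intermediate
18 | N-methyl ammonium iodide of 17 (racemic at C2) | C[N+](C)(C)CC(C(=O)c1cc(C/C=C(\C)CCC=C(C)C)c(OC(C)OCC)cc1OC(C)OCC)c1ccc(OC(C)OCC)cc1OC.[I-] | intermediate
19 | 1-{5-geranyl-2,4-bis(1-ethoxyethoxy)phenyl}-2-[4-(1-ethoxyethoxy)-2-methoxyphenyl]prop-2-en-1-one | C=C(C(=O)c1cc(C/C=C(\C)CCC=C(C)C)c(OC(C)OCC)cc1OC(C)OCC)c1ccc(OC(C)OCC)cc1OC | intermediate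
20 | 1-{5-[(2E)-3,7-dimethylocta-2,6-dien-1-yl]-2,4-dihydroxyphenyl}-2-(4-hydroxy-2-methoxyphenyl)prop-2-en-1-one | C=C(C(=O)c1cc(C/C=C(\C)CCC=C(C)C)c(O)cc1O)c1ccc(O)cc1OC | intermediate
21 | 6-[(2E)-3,7-dimethylocta-2,6-dien-1-yl]-3-(4-hydroxy-2-methoxyphenyl)-2H-chromene-4,7-diol (enol, no stereocentre) | OC1=C(c2ccc(O)cc2OC)COc2cc(O)c(C/C=C(\C)CCC=C(C)C)cc12 | intermediate
22 | (3S)-6-[(2E)-3,7-dimethylocta-2,6-dien-1-yl]-7-hydroxy-3-(4-hydroxy-2-methoxyphenyl)-2,3-dihydro-4H-chromen-4-one | COc1cc(O)ccc1[C@H]1COc2cc(O)c(C/C=C(\C)CCC=C(C)C)cc2C1=O | target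

**Step count and risks**
Total steps: 7. Longest linear sequence: 6 (steps 1, 2, 3, 5, 6, 7; step 4 is a one-step side branch).

Three steps most likely to fail:

Step 7 (the proposed new method). The enantioselectivity of the proton relay is unproven, MeOH and the partly unmasked intermediates may lower it, and cyclisation may be slow; a moderate ee could be raised by recrystallisation. The fallback uses known chemistry only and sets out from 19. PPTS in MeOH removes the three acetals to give 20. A catalytic amount of Et3N then closes the ring by the classical base-mediated oxa-Michael addition to give the racemic isoflavanone F1. Preparative chiral SFC on a polysaccharide phase separates 22 from its (3R)-enantiomer F2, and F2 is re-racemised with catalytic DBU (enolisation at C3) back to F1 and passed through the column again. It comes back to the route at 22.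

Step 2. Over-exchange, SN2' attack (linalyl-type isomer) or partial loss of the E geometry would damage the A-ring fragment. The fallback sets out from 3 and moves the geranyl C–C bond formation from organocopper substitution to palladium cross-coupling. The aryllithium 5 is acylated with 8, through the lithium hemiaminal F3, to give the bromo ketone F4, whose C–Br bond is now activated by the para acyl group. Stille coupling of F4 with (E)-tributyl(geranyl)stannane F5 (made from 4 and Bu3SnLi), Pd(PPh3)4, DMF, 80 °C, transfers the allyl group at its unsubstituted terminus. It comes back to the route at 11, replacing steps 2 and 3.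

Step 6. The α-aryl vinyl ketone 19 is the most fragile isolated intermediate (hetero-Diels–Alder dimerisation, conjugate addition), and the three-stage Mannich sequence may give it in poor yield. The fallback sets out from 14 and replaces the Mannich/ammonium elimination by an aldol/sulfonate elimination. Aqueous formaldehyde with catalytic K2CO3 in THF gives the β-hydroxy ketone F6, which is not electrophilic and can be purified and stored. MsCl/Et3N at 0 °C converts it through the mesylate F7, which eliminates in the flask (E1cB), into 19 just before it is needed. It comes back to the route at 19.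

**Further compounds**
F1 | step 7 | racemic 6-[(2E)-3,7-dimethylocta-2,6-dien-1-yl]-7-hydroxy-3-(4-hydroxy-2-methoxyphenyl)-2,3-dihydro-4H-chromen-4-one | COc1cc(O)ccc1C1COc2cc(O)c(C/C=C(\C)CCC=C(C)C)cc2C1=O
F2 | step 7 | (3R)-6-[(2E)-3,7-dimethylocta-2,6-dien-1-yl]-7-hydroxy-3-(4-hydroxy-2-methoxyphenyl)-2,3-dihydro-4H-chromen-4-one | COc1cc(O)ccc1[C@@H]1COc2cc(O)c(C/C=C(\C)CCC=C(C)C)cc2C1=O
F3 | step 2 | lithium 1-[5-bromo-2,4-bis(1-ethoxyethoxy)phenyl]-1-[methoxy(methyl)amino]ethan-1-olate | CC(O[Li])(N(C)OC)c1cc(Br)c(OC(C)OCC)cc1OC(C)OCC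
F4 | step 2 | 1-[5-bromo-2,4-bis(1-ethoxyethoxy)phenyl]ethan-1-one | CC(=O)c1cc(Br)c(OC(C)OCC)cc1OC(C)OCC
F5 | step 2 | (E)-tributyl(3,7-dimethylocta-2,6-dien-1-yl)stannane | CCCC[Sn](CCCC)(CCCC)C/C=C(\C)CCC=C(C)C
F6 | step 6 | 1-{5-geranyl-2,4-bis(1-ethoxyethoxy)phenyl}-2-[4-(1-ethoxyethoxy)-2-methoxyphenyl]-3-hydroxypropan-1-one (racemic at C2) | OCC(C(=O)c1cc(C/C=C(\C)CCC=C(C)C)c(OC(C)OCC)cc1OC(C)OCC)c1ccc(OC(C)OCC)cc1OC
F7 | step 6 | methanesulfonate of F6 | CS(=O)(=O)OCC(C(=O)c1cc(C/C=C(\C)CCC=C(C)C)c(OC(C)OCC)cc1OC(C)OCC)c1ccc(OC(C)OCC)cc1OC
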